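**Retrosynthetic overview**
1. Last disconnection: the bond between C6 of the arene (ring B of the chromene) and the bridging CH2 on ring A. The forward reaction is conjugate addition of the chromene phenolate to a 2-methylidene-1,3-dione, unmasked from a CH2OMe group. Acid hydrolysis of two enol ethers follows, one of them a 1-ethoxyethenyl group (masked acetyl, installed by Stille coupling at a C–Br bond).
2. Ring A (the 4,4-dimethylcyclohexane-1,3,5-trione ring) comes from 2-bromo-3-ethoxy-4,4-dimethylcyclobutenone and a siloxyalkyne, TIPSO–C≡C–CH2OMe. A Danheiser-type annulation inserts the alkyne between the carbonyl carbon and the brominated carbon of the four-membered ring.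
3. Enabling feature: in ring A the quaternary CMe2 carbon sits between two oxygen-bearing carbons of a 1,3,5-trioxygenated carbocycle. CMe2 and its neighbours map onto a dimethylketene/ethoxyacetylene cyclobutenone; the three oxygens map onto the ketene oxygen, the enol ether oxygen and the ynol ether oxygen. The quaternary carbon blocks aromatization, so the annulation stops at the dienone level of the target.
4. Ring order: four-membered ring (step 1), then ring A (step 4); pyran ring C onto the commercial arene ring B (step 7); union of ring A with rings B/C (step 8).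

Key step: step 4

Remark: ring A is a β-triketone, so the enol tautomer written in the target SMILES and the one formed in the last step are the same compound; the target has no stereocentre.

**Step 1**
Reactants: 1 isobutyryl chloride; 2 ethoxyacetylene
Product: 4 3-ethoxy-4,4-dimethylcyclobut-2-en-1-one, via dimethylketene 3 (not isolated)
Conditions: Et3N (1.2 equiv), 2 (1.5 equiv), MeCN, 0 → 40 °C
Reagents that add atoms: none
Why: Dehydrochlorination of 1 gives dimethylketene, and its thermal [2+2] ketene–alkyne cycloaddition with the electron-rich alkoxyalkyne should join the ketene carbonyl carbon to the alkyne CH and place the ethoxy-bearing carbon next to CMe2.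

**Step 2**
Reactants: 4 3-ethoxy-4,4-dimethylcyclobut-2-en-1-one
Product: 5 2-bromo-3-ethoxy-4,4-dimethylcyclobut-2-en-1-one
Conditions: NBS (1.05 equiv), CH2Cl2, 0 °C → rt
Reagents that add atoms: N-bromosuccinimide, O=C1CCC(=O)N1Br
Why: Electrophilic α-bromination of a vinylogous ester (β-alkoxy enone) should occur at the only vinylic C–H, since C4 is quaternary and offers no other site.

**Step 3**
Reactants: 6 3-methoxyprop-1-yne (methyl propargyl ether)
Product: 9 [(3-methoxyprop-1-yn-1-yl)oxy]triisopropylsilane, via lithium acetylide 7 (not isolated), via lithium ynolate 8 (not isolated)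
Conditions: n-BuLi, THF, −78 °C; LiOOt-Bu (from t-BuOOH and LiN(SiMe3)2), −78 → 0 °C; TIPSOTf, −78 °C → rt
Reagents that add atoms: tert-butyl hydroperoxide, CC(C)(C)OO; triisopropylsilyl trifluoromethanesulfonate, CC(C)[Si](C(C)C)(C(C)C)OS(=O)(=O)C(F)(F)F
Why: Oxygen transfer from lithium tert-butyl peroxide to the lithium acetylide should give the ynolate, which the bulky silyl triflate traps on oxygen (acetylide oxidation/O-silylation route to siloxyalkynes).

**Step 4**
Reactants: 5 2-bromo-3-ethoxy-4,4-dimethylcyclobut-2-en-1-one; 9 [(3-methoxyprop-1-yn-1-yl)oxy]triisopropylsilane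
Product: 13 4-bromo-5-ethoxy-2-(methoxymethyl)-6,6-dimethyl-3-[(triisopropylsilyl)oxy]cyclohexa-2,4-dien-1-one, via bromo(vinyl)ketene 10 (not isolated), via alkenylcyclobutenone 11 (not isolated), via dienylketene 12 (not isolated)
Conditions: 9 (1.5 equiv), toluene, 100 °C, sealed tube
Reagents that add atoms: none
Why: Heating should open 5 by 4π conrotatory electrocyclic cleavage to bromo(vinyl)ketene 10, whose ketene C=C adds siloxyalkyne 9 in a regioselective [2+2] cycloaddition to give 11; a second 4π opening gives dienylketene 12, which closes ring A by thermal 6π disrotatory electrocyclization onto its CMe2 terminus. The closest known reaction type is the Danheiser benzannulation of cyclobutenones with siloxyalkynes, run here in its cyclohexadienone mode because the quaternary terminus cannot tautomerize to a phenol; the same closure returns dienylketenes from photolysed 6,6-disubstituted cyclohexa-2,4-dienones to the dienones. Net, only two bonds are new: ketene carbonyl carbon to the methoxymethyl-bearing alkyne carbon, and brominated ketene carbon to the siloxy-bearing alkyne carbon; the bond from the carbonyl carbon to CMe2 is broken and formed again. No stereocentre is created. The step needs regioselectivity in the [2+2] event, secured by the polarization of the ynol ether (its carbon remote from oxygen attacks the electrophilic ketene carbon), and inward rotation of the alkenyl group when 11 opens, favoured because the bromine donor rotates outward and corrected by reversible re-closure otherwise. Excess 9 should suppress ketene dimerization and the 1,5-hydrogen shift of 10.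

**Step 5**
Reactants: 13 4-bromo-5-ethoxy-2-(methoxymethyl)-6,6-dimethyl-3-[(triisopropylsilyl)oxy]cyclohexa-2,4-dien-1-one; 14 tributyl(1-ethoxyethenyl)stannane
Product: 15 5-ethoxy-4-(1-ethoxyethenyl)-2-(methoxymethyl)-6,6-dimethyl-3-[(triisopropylsilyl)oxy]cyclohexa-2,4-dien-1-one
Conditions: Pd2(dba)3 (5 mol %), P(2-furyl)3, CuI, dioxane, 80 °C; filtration through basic alumina
Reagents that add atoms: none
Why: Stille cross-coupling of an α-bromo vinylogous ester with an α-alkoxyvinylstannane on zerovalent palladium should install the masked acetyl group under neutral conditions that spare the silyl enol ether, the methyl ether and the vinylogous ester, with CuI speeding transmetalation at the flanked carbon.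

**Step 6**
Reactants: 16 2,4,6-trihydroxyacetophenone (anhydrous)
Product: 17 1-[2,6-dihydroxy-4-[(triisopropylsilyl)oxy]phenyl]ethan-1-one
Conditions: TIPSCl (1.05 equiv), imidazole, DMF, 0 °C
Reagents that add atoms: chlorotriisopropylsilane, CC(C)[Si](Cl)(C(C)C)C(C)C
Why: Regioselective O-silylation should take the para hydroxyl, which is the most acidic, the least hindered and the only one not hydrogen-bonded to the acetyl group.

**Step 7**
Reactants: 17 1-[2,6-dihydroxy-4-[(triisopropylsilyl)oxy]phenyl]ethan-1-one; 18 3-methylbut-2-enal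
Product: 20 1-[7-hydroxy-2,2-dimethyl-5-[(triisopropylsilyl)oxy]-2H-chromen-8-yl]ethan-1-one, via o-quinone methide 19 (not isolated)
Conditions: 18 (1.1 equiv), ethylenediammonium diacetate (10 mol %), toluene, 110 °C
Reagents that add atoms: none
Why: Amine-catalysed Knoevenagel-type condensation at a ring CH followed by oxa-6π electrocyclization (chromenylation of a phloroglucinol-type phenol) should build ring C; with the para oxygen silylated, the pyran oxygen can only come from the hydroxyl next to the acetyl group, which fixes the 8-acetyl regiochemistry.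

**Step 8**
Reactants: 15 5-ethoxy-4-(1-ethoxyethenyl)-2-(methoxymethyl)-6,6-dimethyl-3-[(triisopropylsilyl)oxy]cyclohexa-2,4-dien-1-one; 20 1-[7-hydroxy-2,2-dimethyl-5-[(triisopropylsilyl)oxy]-2H-chromen-8-yl]ethan-1-one
Product: 25 2-acetyl-6-[(8-acetyl-5,7-dihydroxy-2,2-dimethyl-2H-chromen-6-yl)methyl]-3,5-dihydroxy-4,4-dimethylcyclohexa-2,5-dien-1-one (target), via desilylated enol 21 (not isolated), via chromene diol 22 (not isolated), via methylidene dione 23 (not isolated), via coupled enol ether 24 (not isolated)
Conditions: TBAF (2.2 equiv, dried over 4 Å MS), THF, 0 → 40 °C (20 first, then 15 added slowly); then 1 M HCl (aq.), THF, rt → 40 °C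
Reagents that add atoms: water, O
Why: Fluoride should free the enolate of 21 and the phenolate of 22, E1cB loss of methoxide should give the 2-methylidene-1,3-dione 23, which C6 of the phenolate traps by conjugate addition (the carbon–carbon bond-forming half of the classical formaldehyde methylene-bridge coupling of acylphloroglucinols), and aqueous acid should then hydrolyse the 1-ethoxyethenyl group to the acetyl group and the doubly activated vinylogous ester to the enol.

**Compound list**
1 | isobutyryl chloride | CC(C)C(=O)Cl | starting material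
2 | ethoxyacetylene | CCOC#C | starting material
3 | dimethylketene | CC(C)=C=O | intermediate (not isolated)
4 | 3-ethoxy-4,4-dimethylcyclobut-2-en-1-one | CCOC1=CC(=O)C1(C)C | intermediate
5 | 2-bromo-3-ethoxy-4,4-dimethylcyclobut-2-en-1-one | CCOC1=C(Br)C(=O)C1(C)C | intermediate
6 | 3-methoxyprop-1-yne | COCC#C | starting material
7 | lithium 3-methoxyprop-1-yn-1-ide | [Li]C#CCOC | intermediate (not isolated)
8 | lithium 3-methoxyprop-1-yn-1-olate | [Li]OC#CCOC | intermediate (not isolated)
9 | [(3-methoxyprop-1-yn-1-yl)oxy]triisopropylsilane | COCC#CO[Si](C(C)C)(C(C)C)C(C)C | intermediate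
10 | 2-bromo-3-ethoxy-4-methylpenta-1,3-dien-1-one | O=C=C(Br)C(OCC)=C(C)C | intermediate (not isolated)
11 | 4-bromo-4-(1-ethoxy-2-methylprop-1-en-1-yl)-2-(methoxymethyl)-3-[(triisopropylsilyl)oxy]cyclobut-2-en-1-one | O=C1C(COC)=C(O[Si](C(C)C)(C(C)C)C(C)C)C1(Br)C(OCC)=C(C)C | intermediate (not isolated)
12 | (3Z)-4-bromo-5-ethoxy-2-(methoxymethyl)-6-methyl-3-[(triisopropylsilyl)oxy]hepta-1,3,5-trien-1-one | O=C=C(COC)/C(O[Si](C(C)C)(C(C)C)C(C)C)=C(Br)\C(OCC)=C(C)C | intermediate (not isolated)
13 | 4-bromo-5-ethoxy-2-(methoxymethyl)-6,6-dimethyl-3-[(triisopropylsilyl)oxy]cyclohexa-2,4-dien-1-one | O=C1C(COC)=C(O[Si](C(C)C)(C(C)C)C(C)C)C(Br)=C(OCC)C1(C)C | intermediate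
14 | tributyl(1-ethoxyethenyl)stannane | CCCC[Sn](CCCC)(CCCC)C(=C)OCC | starting material
15 | 5-ethoxy-4-(1-ethoxyethenyl)-2-(methoxymethyl)-6,6-dimethyl-3-[(triisopropylsilyl)oxy]cyclohexa-2,4-dien-1-one | O=C1C(COC)=C(O[Si](C(C)C)(C(C)C)C(C)C)C(C(=C)OCC)=C(OCC)C1(C)C | intermediate
16 | 2,4,6-trihydroxyacetophenone | CC(=O)c1c(O)cc(O)cc1O | starting material
17 | 1-[2,6-dihydroxy-4-[(triisopropylsilyl)oxy]phenyl]ethan-1-one | CC(=O)c1c(O)cc(O[Si](C(C)C)(C(C)C)C(C)C)cc1O | intermediate
18 | 3-methylbut-2-enal | CC(C)=CC=O | starting material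
19 | 2-acetyl-3-hydroxy-6-(3-methylbut-2-en-1-ylidene)-5-[(triisopropylsilyl)oxy]cyclohexa-2,4-dien-1-one | CC(=O)C1=C(O)C=C(O[Si](C(C)C)(C(C)C)C(C)C)C(=CC=C(C)C)C1=O | intermediate (not isolated)
20 | 1-[7-hydroxy-2,2-dimethyl-5-[(triisopropylsilyl)oxy]-2H-chromen-8-yl]ethan-1-one | CC(=O)c1c(O)cc(O[Si](C(C)C)(C(C)C)C(C)C)c2C=CC(C)(C)Oc12 | intermediate
21 | 5-ethoxy-4-(1-ethoxyethenyl)-3-hydroxy-2-(methoxymethyl)-6,6-dimethylcyclohexa-2,4-dien-1-one (present as its enolate) | O=C1C(COC)=C(O)C(C(=C)OCC)=C(OCC)C1(C)C | intermediate (not isolated)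
22 | 1-(5,7-dihydroxy-2,2-dimethyl-2H-chromen-8-yl)ethan-1-one (present as its phenolate) | CC(=O)c1c(O)cc(O)c2C=CC(C)(C)Oc12 | intermediate (not isolated)
23 | 5-ethoxy-4-(1-ethoxyethenyl)-6,6-dimethyl-2-methylidenecyclohex-4-ene-1,3-dione | C=C1C(=O)C(C(=C)OCC)=C(OCC)C(C)(C)C1=O | intermediate (not isolated)
24 | 2-[(8-acetyl-5,7-dihydroxy-2,2-dimethyl-2H-chromen-6-yl)methyl]-5-ethoxy-4-(1-ethoxyethenyl)-3-hydroxy-6,6-dimethylcyclohexa-2,4-dien-1-one | O=C1C(Cc2c(O)c3C=CC(C)(C)Oc3c(C(C)=O)c2O)=C(O)C(C(=C)OCC)=C(OCC)C1(C)C | intermediate (not isolated)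
25 | 2-acetyl-6-[(8-acetyl-5,7-dihydroxy-2,2-dimethyl-2H-chromen-6-yl)methyl]-3,5-dihydroxy-4,4-dimethylcyclohexa-2,5-dien-1-one | CC(=O)C1=C(O)C(C)(C)C(O)=C(Cc2c(O)c3c(c(C(C)=O)c2O)OC(C)(C)C=C3)C1=O | target

**Step count and risks**
Total steps: 8. Longest linear sequence: 5 (steps 1, 2, 4, 5, 8).

Step 4. The electrocyclic opening of the hindered, donor-stabilized cyclobutenone may be slow, so that the ketene dimerizes or undergoes a 1,5-hydrogen shift. Bromide may also be lost from the transient tertiary α-bromo ketone, or the alkenyl group may rotate outward and give a dienylketene that oligomerizes instead of closing. The fallback gives up the annulation for classical dearomative alkylation; it sets out from 16 and 20 and comes back to the route at 25. Twofold C-methylation of 16 (MeI, NaOMe, MeOH, 0 °C → rt) should give 2-acetyl-3,5-dihydroxy-4,4-dimethylcyclohexa-2,5-dien-1-one F1. Separately, 20 is desilylated (TBAF, THF) to 22, which is isolated this time. F1, 22 and aqueous formaldehyde are then condensed in dilute KOH at 0 °C to 25; the symmetrical dimers expected alongside have to be separated.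

Step 8. Expulsion of methoxide may be sluggish, the methide may be intercepted by water or by a second enolate, formaldehyde may be released and scramble the halves into symmetrical dimers, or hydrolysis of the hindered vinylogous ester may stall. The fallback replaces in situ trapping by an isolated Mannich base; it sets out from 15 and 20 and comes back at 25. Compound 15 is treated with TBAF in THF in the presence of excess dimethylamine and then with dilute HCl; this should give 2-acetyl-6-[(dimethylamino)methyl]-3,5-dihydroxy-4,4-dimethylcyclohexa-2,5-dien-1-one F2, isolated as its hydrochloride. Compound 22 is prepared and isolated from 20 (TBAF, THF). Heating F2 with 22 in dioxane at 90 °C should expel the amine and deliver 25 by the same conjugate addition.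

Step 5. Oxidative addition and transmetalation at the ring carbon flanked by the siloxy and ethoxy groups may be slow, leaving protodebromination or loss of the silyl group as the main processes. The fallback moves the cross-coupling to the unhindered four-membered ring and carries the acetyl group through the annulation as a ketal, which avoids both an acylketene and a second vinyl group on the ketene. It sets out from 5 and 14 and comes back at 25. Stille coupling (Pd(PPh3)4, CuI, DMF, 50 °C) should give 3-ethoxy-2-(1-ethoxyethenyl)-4,4-dimethylcyclobut-2-en-1-one F3. Exchange with ethylene glycol (PPTS, CH2Cl2, rt) gives 3-ethoxy-4,4-dimethyl-2-(2-methyl-1,3-dioxolan-2-yl)cyclobut-2-en-1-one F4. Annulation of F4 with 9 under the conditions of step 4 gives 5-ethoxy-2-(methoxymethyl)-6,6-dimethyl-4-(2-methyl-1,3-dioxolan-2-yl)-3-[(triisopropylsilyl)oxy]cyclohexa-2,4-dien-1-one F5. F5 then takes the place of 15 in step 8, whose acid stage also opens the dioxolane, and gives 25.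

**Further compounds**
F1 | step 4 | 2-acetyl-3,5-dihydroxy-4,4-dimethylcyclohexa-2,5-dien-1-one | CC(=O)C1=C(O)C(C)(C)C(O)=CC1=O
F2 | step 8 | 2-acetyl-6-[(dimethylamino)methyl]-3,5-dihydroxy-4,4-dimethylcyclohexa-2,5-dien-1-one | CC(=O)C1=C(O)C(C)(C)C(O)=C(CN(C)C)C1=O
F3 | step 5 | 3-ethoxy-2-(1-ethoxyethenyl)-4,4-dimethylcyclobut-2-en-1-one | CCOC(=C)C1=C(OCC)C(C)(C)C1=O
F4 | step 5 | 3-ethoxy-4,4-dimethyl-2-(2-methyl-1,3-dioxolan-2-yl)cyclobut-2-en-1-one | CCOC1=C(C2(C)OCCO2)C(=O)C1(C)C
F5 | step 5 | 5-ethoxy-2-(methoxymethyl)-6,6-dimethyl-4-(2-methyl-1,3-dioxolan-2-yl)-3-[(triisopropylsilyl)oxy]cyclohexa-2,4-dien-1-one | O=C1C(COC)=C(O[Si](C(C)C)(C(C)C)C(C)C)C(C2(C)OCCO2)=C(OCC)C1(C)C
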